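The octane chain (C1 benzylic, C8 methyl) is cut at C3–C4 and C5–C6: C4–C5 and C6–C7 are two acetaldehyde units added in series to the aldehyde carbon C3 of 3-(4-hydroxy-3-methoxyphenyl)propanal. The key step exploits the syn-3,5-dioxygenated C3–C7 stretch. A 2-deoxyribose-5-phosphate aldolase should forge both bonds and both carbinol centres (C3, C5) in one operation, while the C3 hydroxyl captures the C7 aldehyde as a six-membered oxane lactol (ring atoms: that oxygen and C3–C7). The precursor is the unprotected, α-unbranched arylpropanal, made in one Heck step. Methylenation at C7, hydrogenation, peracetylation and phenol-selective deacetylation then give the target.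

Key step: step 2

Remarks on the chemistry:
- Lactol 7 is carried on as its anomer mixture, because the anomeric carbon becomes the achiral C7 in step 3.
- Lactol 7 and hydroxy aldehyde 6 are ring–chain tautomers. Compound 6 is counted once, where it is formed (step 2), and step 3 draws on the same equilibrium.
- The aryl iodide is chosen over the bromide so that the Heck step can run near room temperature.

Step 1
Reactants: 1 4-iodo-2-methoxyphenol; 2 allyl alcohol (prop-2-en-1-ol)
Product: 3 3-(4-hydroxy-3-methoxyphenyl)propanal
Conditions: Pd(OAc)2 (2 mol%), Bu4NCl (1 equiv), NaHCO3 (2.5 equiv), DMF, 40 °C, N2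
Reagents that add atoms: none
Why: Mizoroki–Heck arylation of an allylic alcohol under ligand-free phase-transfer conditions, in which the aryl iodide adds readily to zerovalent palladium, the aryl group is delivered to the terminal alkene carbon, and β-hydride elimination toward the carbinol carbon gives the saturated aldehyde directly; free phenols are tolerated.

Step 2
Reactants: 3 3-(4-hydroxy-3-methoxyphenyl)propanal; 4 acetaldehyde (two equivalents incorporated)
Product: 7 (2RS,4R,6R)-6-[2-(4-hydroxy-3-methoxyphenyl)ethyl]oxane-2,4-diol, via mono-aldol hydroxy aldehyde 5 (not isolated), via open-chain dihydroxy aldehyde 6 (not isolated)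
Conditions: 2-deoxyribose-5-phosphate aldolase (E. coli enzyme or a variant engineered for acetaldehyde tolerance and a wider acceptor pocket), triethanolamine buffer pH 7.5, DMSO (10% v/v), 25 °C; acetaldehyde (2.5 equiv) fed slowly
Reagents that add atoms: none
Why: Proposed new method: the active-site lysine condenses with acetaldehyde to an enamine that adds to the si face of the aldehyde carbon of compound 3 (bond C3–C4), hydrolysis releases 5, and 5 returns as acceptor for a second enamine addition with the same facial sense (bond C5–C6) to give 6; the closest known reaction is the same enzyme's sequential double addition of acetaldehyde to 2-haloacetaldehydes and similar small acceptors, which gives the statin-type trideoxyhexose lactols, and the extension to a 3-arylpropanal acceptor is the unproven part. The oxane ring closes spontaneously by 6-exo-trig hemiacetalisation of the C3 hydroxyl onto the C7 aldehyde, which takes 6 out of the aldol equilibrium and blocks a third addition. Both new stereocentres (C3 as R and C5 as S in the octane numbering of the target; 6R and 4R in lactol 7, mutually syn) are fixed by the enzyme active site and not by the substrate. The step needs cross-aldol selectivity over self-condensation of acetaldehyde: compound 3 is too large for the donor site and can only serve as acceptor, it is unbranched at its α-carbon and buffer-compatible through its free phenol, and slow feeding keeps the acetaldehyde concentration low so that compound 3 competes for the acceptor site.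

Step 3
Reactants: 7 (2RS,4R,6R)-6-[2-(4-hydroxy-3-methoxyphenyl)ethyl]oxane-2,4-diol
Product: 8 (3R,5S)-1-(4-hydroxy-3-methoxyphenyl)oct-7-ene-3,5-diol
Conditions: Ph3PCH3Br (5 equiv), KOtBu (5 equiv), THF, 0 °C to 40 °C
Reagents that add atoms: methyltriphenylphosphonium bromide, C[P+](c1ccccc1)(c1ccccc1)c1ccccc1.[Br-]
Why: Wittig methylenation of an unprotected 2-deoxy lactol, in which the basic medium shifts the hemiacetal to the alkoxide of its ring-opened aldehyde tautomer and the non-stabilised ylide traps that aldehyde as it is released (the excess covers the phenol and hydroxyl protons), as is routinely done with unprotected 2-deoxy sugars; neither carbinol centre is involved.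

Step 4
Reactants: 8 (3R,5S)-1-(4-hydroxy-3-methoxyphenyl)oct-7-ene-3,5-diol
Product: 9 (3R,5S)-1-(4-hydroxy-3-methoxyphenyl)octane-3,5-diol
Conditions: H2 (1 atm), Pd/C (10 wt% Pd), EtOAc, rt
Reagents that add atoms: none
Why: Heterogeneous catalytic hydrogenation of a terminal alkene; the molecule has no benzylic C–O bond to hydrogenolyse and the carbinol centres are untouched.

Step 5
Reactants: 9 (3R,5S)-1-(4-hydroxy-3-methoxyphenyl)octane-3,5-diol
Product: 10 4-[(3R,5S)-3,5-bis(acetyloxy)octyl]-2-methoxyphenyl acetate
Conditions: Ac2O (6 equiv), pyridine, DMAP (cat.), CH2Cl2, 0 °C to rt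
Reagents that add atoms: acetic anhydride, CC(=O)OC(C)=O
Why: DMAP-catalysed exhaustive O-acetylation esterifies both secondary alcohols and the phenol, so no selectivity between them is required at this stage, and no bond to a stereocentre is broken.

Step 6
Reactants: 10 4-[(3R,5S)-3,5-bis(acetyloxy)octyl]-2-methoxyphenyl acetate
Product: 11 (3R,5S)-1-(4-hydroxy-3-methoxyphenyl)octane-3,5-diyl diacetate
Conditions: pyrrolidine (1.5 equiv), MeCN, 0 °C to rt
Reagents that add atoms: none
Why: Chemoselective aminolysis, in which the aryl acetate with its good phenoxide leaving group is cleaved by a secondary amine much faster than the two secondary alkyl acetates, a standard way to free a phenol beside aliphatic acetates.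

Compound list
1 | 4-iodo-2-methoxyphenol | COc1cc(I)ccc1O | starting material
2 | allyl alcohol (prop-2-en-1-ol) | C=CCO | starting material
3 | 3-(4-hydroxy-3-methoxyphenyl)propanal | O=CCCc1ccc(O)c(OC)c1 | intermediate
4 | acetaldehyde | CC=O | starting material
5 | (3R)-3-hydroxy-5-(4-hydroxy-3-methoxyphenyl)pentanal (not isolated) | O=CC[C@H](O)CCc1ccc(O)c(OC)c1 | intermediate
6 | (3R,5R)-3,5-dihydroxy-7-(4-hydroxy-3-methoxyphenyl)heptanal (not isolated) | O=CC[C@H](O)C[C@H](O)CCc1ccc(O)c(OC)c1 | intermediate
7 | (2RS,4R,6R)-6-[2-(4-hydroxy-3-methoxyphenyl)ethyl]oxane-2,4-diol (anomer mixture) | OC1C[C@H](O)C[C@@H](CCc2ccc(O)c(OC)c2)O1 | intermediate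
8 | (3R,5S)-1-(4-hydroxy-3-methoxyphenyl)oct-7-ene-3,5-diol | C=CC[C@H](O)C[C@H](O)CCc1ccc(O)c(OC)c1 | intermediate
9 | (3R,5S)-1-(4-hydroxy-3-methoxyphenyl)octane-3,5-diol | CCC[C@H](O)C[C@H](O)CCc1ccc(O)c(OC)c1 | intermediate
10 | 4-[(3R,5S)-3,5-bis(acetyloxy)octyl]-2-methoxyphenyl acetate | CCC[C@@H](C[C@@H](CCc1ccc(OC(C)=O)c(OC)c1)OC(C)=O)OC(C)=O | intermediate
11 | (3R,5S)-1-(4-hydroxy-3-methoxyphenyl)octane-3,5-diyl diacetate | CCC[C@@H](C[C@@H](CCc1ccc(O)c(OC)c1)OC(C)=O)OC(C)=O | target

Total step count: 6. Longest linear sequence: 6 steps (1 to 11).

Steps most likely to fail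

Step 2 (the proposed new method). The lipophilic acceptor may not be taken up by the active site, so that self-condensation of acetaldehyde dominates. The sequence may also stop after the first addition, or the enzyme may be deactivated by acetaldehyde. The fallback uses known chemistry, sets out from compound 3 and comes back at compound 9. Thioacetalisation with propane-1,3-dithiol (BF3·OEt2, CH2Cl2, 0 °C) should give the dithiane 4-[2-(1,3-dithian-2-yl)ethyl]-2-methoxyphenol F1. Double deprotonation (n-BuLi, 2.2 equiv, THF, −30 °C; lithium phenoxide plus 2-lithiodithiane) and Corey–Seebach opening of commercial (S)-2-propyloxirane (CCC[C@H]1CO1) at its CH2 terminus should give (2S)-1-{2-[2-(4-hydroxy-3-methoxyphenyl)ethyl]-1,3-dithian-2-yl}pentan-2-ol F2; the C5 centre is bought with the epoxide. Alkylative dithiane hydrolysis (MeI, CaCO3, aqueous MeCN, 40 °C) should release the β-hydroxy ketone (5S)-5-hydroxy-1-(4-hydroxy-3-methoxyphenyl)octan-3-one F3. A Narasaka–Prasad reduction (Et2BOMe, NaBH4, THF/MeOH, −78 °C), in which the boron chelate directs external hydride to the syn-1,3-diol, should then set C3 as R and deliver compound 9.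

Step 3. Under the strongly basic ylide conditions the ring-opened β-hydroxy aldehyde may fragment by retro-aldol cleavage or dehydrate, which would erode material and the C5 configuration, or the lactol may open too slowly. The fallback sets out from compound 7 and comes back at compound 9. Ohira–Bestmann homologation (dimethyl (1-diazo-2-oxopropyl)phosphonate, K2CO3, MeOH, rt) works under much weaker base through an alkylidene carbene 1,2-shift and should give the terminal alkyne (3R,5S)-1-(4-hydroxy-3-methoxyphenyl)oct-7-yne-3,5-diol F4. Exhaustive hydrogenation of F4 under the conditions of step 4 gives compound 9.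

Step 1. Insertion with the wrong regiochemistry (branched 2-arylpropanal), β-hydride elimination away from the carbinol carbon (cinnamyl-type alcohol) and base-induced self-aldol condensation of the product aldehyde may lower the return. The fallback sets out from compound 1 and comes back at compound 3. Hydroboration of acrolein diethyl acetal with 9-BBN (THF, rt) followed by B-alkyl Suzuki–Miyaura coupling with compound 1 (Pd(dppf)Cl2, K3PO4, DMF/H2O, 60 °C) should give the acetal 4-(3,3-diethoxypropyl)-2-methoxyphenol F5, with the linear chain fixed by the anti-Markovnikov hydroboration. Mild acid hydrolysis (aqueous HCl, THF, rt) then gives compound 3.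

Further compounds
F1 | step 2 | 4-[2-(1,3-dithian-2-yl)ethyl]-2-methoxyphenol | COc1cc(CCC2SCCCS2)ccc1O
F2 | step 2 | (2S)-1-{2-[2-(4-hydroxy-3-methoxyphenyl)ethyl]-1,3-dithian-2-yl}pentan-2-ol | CCC[C@H](O)CC1(CCc2ccc(O)c(OC)c2)SCCCS1
F3 | step 2 | (5S)-5-hydroxy-1-(4-hydroxy-3-methoxyphenyl)octan-3-one | CCC[C@H](O)CC(=O)CCc1ccc(O)c(OC)c1
F4 | step 3 | (3R,5S)-1-(4-hydroxy-3-methoxyphenyl)oct-7-yne-3,5-diol | C#CC[C@H](O)C[C@H](O)CCc1ccc(O)c(OC)c1
F5 | step 1 | 4-(3,3-diethoxypropyl)-2-methoxyphenol | CCOC(CCc1ccc(O)c(OC)c1)OCC
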